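**Plan**

1. Atoms are numbered from the ether end: C1 (OCH2), C2, C3 (side-chain carbinol), C4, C5, C6 (ring CH), C7 (ring C(CH3)OH), C8, C9, C10 (ring CHOH), C11 (ring C(CH3)2). The target is read as (3R,6R,7S,10S).
2. Retrosynthetic cuts: the aryl ether O–C1 (Mitsunobu), C7–CH3 (methyl addition to a C7 ketone unmasked from a nitro group), the ring bond C7–C8 (nitronate conjugate addition), C9–C10 (vinyl addition), C6–C11 (aldehyde-to-nitroalkene Michael addition) and C6–C7 (Henry reaction).
3. Enabling feature: in the ring C6–C11 the oxygenated carbons C7 and C10 are 1,4-related, which is the pattern of a γ-nitro ketone (C7 nitro as latent carbonyl, C10 ketone). C1–C6 with the (3R) carbinol is the chain of (R)-linalool.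
4. Forward order: linalool is cut down to the C1–C6 aldehyde, extended to the nitroalkene, joined to isobutyraldehyde (C10, C11), vinylated and oxidised. The only ring then closes by the nitronate Michael addition. C10 is reduced, C7 is unmasked and methylated, and the coumarin is attached last.
5. Stereochemistry: C3 comes from (R)-linalool and C6 from the amine–thiourea catalyst. C10 (axial OH) and C7 (equatorial CH3) are relayed from C6 by a bulky hydride and an organocerium reagent.

Key step: step 8

Remark: the sense of induction in step 5 is assumed from the usual enamine/thiourea model and the (1R,2R) catalyst is written; should it prove opposite, the (1S,2S) enantiomer of the same catalyst is used.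
Remark: the C10 hydroxyl is carried unprotected from step 9 on, so the reagents of steps 11 and 12 are used in excess.

**Route**

Step 1
Reactants: 1 (R)-linalool
Product: 2 triethyl{[(3R)-3,7-dimethylocta-1,6-dien-3-yl]oxy}silane
Conditions: Et3SiOTf, 2,6-lutidine, CH2Cl2, −78 → 0 °C
Reagents that add atoms: triethylsilyl trifluoromethanesulfonate, CC[Si](CC)(CC)OS(=O)(=O)C(F)(F)F
Why: Silylation of a hindered tertiary allylic alcohol with a silyl triflate and 2,6-lutidine is standard, and it keeps the C3 oxygen from adding to the nitroalkene and the enone that follow; C3 is untouched.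

Step 2
Reactants: 2 triethyl{[(3R)-3,7-dimethylocta-1,6-dien-3-yl]oxy}silane
Product: 4 (4R)-4-methyl-4-[(triethylsilyl)oxy]hex-5-enal, via secondary ozonide 3 (not isolated)
Conditions: O3, CH2Cl2, −78 °C (Sudan Red 7B end point); Me2S, −78 °C → rt
Reagents that add atoms: ozone, [O-][O+]=O
Why: Ozonolysis with reductive work-up cleaves the electron-rich trisubstituted alkene far faster than the monosubstituted vinyl group next to the silyloxy-bearing quaternary carbon, so titration of ozone to the indicator end point should leave C1=C2 intact.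

Step 3
Reactants: 4 (4R)-4-methyl-4-[(triethylsilyl)oxy]hex-5-enal; 5 nitromethane
Product: 6 (5R)-5-methyl-1-nitro-5-[(triethylsilyl)oxy]hept-6-en-2-ol (both C2 epimers)
Conditions: MeNO2 (10 equiv), t-BuOK (10 mol %), THF/t-BuOH, 0 °C → rt
Reagents that add atoms: none
Why: Base-catalysed Henry (nitroaldol) reaction of an unhindered aldehyde with excess nitromethane forms C6–C7; the carbinol centre arises as a mixture and is removed in step 4.

Step 4
Reactants: 6 (5R)-5-methyl-1-nitro-5-[(triethylsilyl)oxy]hept-6-en-2-ol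
Product: 8 (1E,5R)-5-methyl-1-nitro-5-[(triethylsilyl)oxy]hepta-1,6-diene, via nitro mesylate 7 (not isolated)
Conditions: MsCl, Et3N, CH2Cl2, −20 → 0 °C
Reagents that add atoms: none
Why: Mesylation followed by base-induced E1cB elimination is the usual dehydration of β-nitro alcohols and gives the conjugated (E)-nitroalkene as the thermodynamically preferred isomer.

Step 5
Reactants: 8 (1E,5R)-5-methyl-1-nitro-5-[(triethylsilyl)oxy]hepta-1,6-diene; 9 isobutyraldehyde
Product: 10 (3R,6R)-2,2,6-trimethyl-3-(nitromethyl)-6-[(triethylsilyl)oxy]oct-7-enal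
Conditions: isobutyraldehyde (3 equiv), 1-[(1R,2R)-2-aminocyclohexyl]-3-[3,5-bis(trifluoromethyl)phenyl]thiourea (15 mol %), H2O (2 equiv), CH2Cl2, rt
Reagents that add atoms: none
Why: Enamine-mediated asymmetric Michael addition of an α,α-disubstituted aldehyde to a nitroalkene: the primary amine forms the enamine of isobutyraldehyde, the thiourea holds the nitro group, and C11 is delivered to the Si face of C6 under catalyst control, which sets (6R) (C3 in the name of 10) independently of the remote C3 centre.

Step 6
Reactants: 10 (3R,6R)-2,2,6-trimethyl-3-(nitromethyl)-6-[(triethylsilyl)oxy]oct-7-enal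
Product: 12 (5R,8R)-4,4,8-trimethyl-5-(nitromethyl)-8-[(triethylsilyl)oxy]deca-1,9-dien-3-ol (both C3 epimers), via bromomagnesium nitronate 11 (not isolated)
Conditions: CH2=CHMgBr (2.5 equiv), THF, −78 °C (aldehyde added to the reagent); AcOH, −78 °C → rt
Reagents that add atoms: vinylmagnesium bromide, C=C[Mg]Br
Why: Grignard 1,2-addition to a non-enolisable neopentyl aldehyde: the first equivalent is spent in turning CH2NO2 into its magnesium nitronate, which should be inert to more reagent at −78 °C and is returned to the nitroalkane by the cold acetic acid quench, while the second equivalent adds to the aldehyde and gives the C10 carbinol as an epimer mixture that step 7 removes.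

Step 7
Reactants: 12 (5R,8R)-4,4,8-trimethyl-5-(nitromethyl)-8-[(triethylsilyl)oxy]deca-1,9-dien-3-ol
Product: 13 (5R,8R)-4,4,8-trimethyl-5-(nitromethyl)-8-[(triethylsilyl)oxy]deca-1,9-dien-3-one
Conditions: Dess–Martin periodinane, pyridine, CH2Cl2, 0 °C → rt
Reagents that add atoms: none
Why: Dess–Martin oxidation of a secondary allylic alcohol under pyridine buffering merges both C10 epimers into the vinyl ketone without touching the silyl ether or the nitro group; the neighbouring C11 is quaternary, so nothing can epimerise.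

Step 8
Reactants: 13 (5R,8R)-4,4,8-trimethyl-5-(nitromethyl)-8-[(triethylsilyl)oxy]deca-1,9-dien-3-one
Product: 14 (3R,4R)-2,2-dimethyl-3-{(3R)-3-methyl-3-[(triethylsilyl)oxy]pent-4-en-1-yl}-4-nitrocyclohexan-1-one
Conditions: DBU (0.3 equiv), MeCN (0.01 M), 0 °C → rt
Reagents that add atoms: none
Why: DBU removes a proton from the C7 nitromethyl group and the carbon of the resulting nitronate adds to the terminal enone carbon C8, after which the enolate is protonated to the C10 ketone. The closest known reaction type is the intramolecular Michael addition of a nitronate to an enone, an established way to 4-nitrocyclohexanones. The ring C6–C7–C8–C9–C10–C11 closes in the 6-endo-trig mode. The new stereocentre C7 is controlled by the resident C6 centre under thermodynamic conditions, since the carbon next to the nitro group stays epimerisable in the presence of DBU and should settle with the nitro group equatorial and trans to the C6 side chain; its configuration is of no consequence because C7 becomes a carbonyl carbon in step 10. The step needs ring closure to outrun intermolecular addition and polymerisation of the vinyl ketone, which high dilution and the quaternary C11 between the two reacting arms (Thorpe–Ingold effect) should secure. C6 carries no acidic hydrogen and the nitro group ends up γ to the ketone, so neither epimerisation at C6 nor loss of nitrous acid is expected.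

Step 9
Reactants: 14 (3R,4R)-2,2-dimethyl-3-{(3R)-3-methyl-3-[(triethylsilyl)oxy]pent-4-en-1-yl}-4-nitrocyclohexan-1-one
Product: 15 (1S,3R,4R)-2,2-dimethyl-3-{(3R)-3-methyl-3-[(triethylsilyl)oxy]pent-4-en-1-yl}-4-nitrocyclohexan-1-ol
Conditions: LiBH(s-Bu)3 (1.5 equiv), THF, −78 °C; aq NH4Cl (no peroxide work-up)
Reagents that add atoms: none
Why: Reduction with a bulky trialkylborohydride: in the chair that keeps the C6 chain and the C7 nitro group equatorial the reagent should attack C10 from the equatorial side, as with 4,4-dimethyl-3-oxo terpenoids, and place the hydroxyl axial and trans to the side chain (10S), while the nitro group is not reduced and any deprotonation at C7 is harmless because that centre becomes a carbonyl in step 10.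

Step 10
Reactants: 15 (1S,3R,4R)-2,2-dimethyl-3-{(3R)-3-methyl-3-[(triethylsilyl)oxy]pent-4-en-1-yl}-4-nitrocyclohexan-1-ol
Product: 17 (2R,4S)-4-hydroxy-3,3-dimethyl-2-{(3R)-3-methyl-3-[(triethylsilyl)oxy]pent-4-en-1-yl}cyclohexan-1-one, via sodium nitronate 16 (not isolated)
Conditions: NaOMe, MeOH, 0 °C; then aq TiCl3, NH4OAc (pH 5–6), 0 °C → rt
Reagents that add atoms: water, O
Why: Nef reaction in its reductive form: the nitronate is reduced by trivalent titanium to the imine, which is hydrolysed at pH 5–6 to the C7 ketone under conditions that should spare the silyl ether, the vinyl group and the enolisable C6 centre.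

Step 11
Reactants: 17 (2R,4S)-4-hydroxy-3,3-dimethyl-2-{(3R)-3-methyl-3-[(triethylsilyl)oxy]pent-4-en-1-yl}cyclohexan-1-one
Product: 18 (1S,2R,4S)-1,3,3-trimethyl-2-{(3R)-3-methyl-3-[(triethylsilyl)oxy]pent-4-en-1-yl}cyclohexane-1,4-diol
Conditions: MeLi, CeCl3 (MeCeCl2, 4 equiv), THF, −78 °C; aq NH4Cl
Reagents that add atoms: methyllithium (used as MeCeCl2), [Li]C
Why: 1,2-Addition of a weakly basic organocerium reagent to an enolisable ketone: the methyl group should enter C7 along the equatorial path anti to the C6 side chain, the axial path being closed by the axial methyl group on C11, which gives the axial hydroxyl cis to the side chain (7S) without enolisation towards C6.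

Step 12
Reactants: 18 (1S,2R,4S)-1,3,3-trimethyl-2-{(3R)-3-methyl-3-[(triethylsilyl)oxy]pent-4-en-1-yl}cyclohexane-1,4-diol
Product: 20 (1S,2R,4S)-2-{(3R)-5-hydroxy-3-methyl-3-[(triethylsilyl)oxy]pentyl}-1,3,3-trimethylcyclohexane-1,4-diol, via trialkylborane 19 (not isolated)
Conditions: 9-BBN (4 equiv), THF, 0 °C → rt; aq NaOH, H2O2, 0 °C
Reagents that add atoms: hydrogen peroxide, OO
Why: Hydroboration–oxidation with the bulky, regioselective 9-borabicyclo[3.3.1]nonane places boron on the terminal carbon C1 of the only alkene, and alkaline peroxide oxidation with retention gives the primary alcohol; the free hydroxyls only consume some reagent.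

Step 13
Reactants: 20 (1S,2R,4S)-2-{(3R)-5-hydroxy-3-methyl-3-[(triethylsilyl)oxy]pentyl}-1,3,3-trimethylcyclohexane-1,4-diol; 21 umbelliferone (7-hydroxy-2H-chromen-2-one)
Product: 22 7-({(3R)-5-[(1R,3S,6S)-3,6-dihydroxy-2,2,6-trimethylcyclohexyl]-3-methyl-3-[(triethylsilyl)oxy]pentyl}oxy)-2H-chromen-2-one
Conditions: PPh3, DIAD, THF, 0 °C → rt
Reagents that add atoms: none
Why: Mitsunobu etherification of the primary alcohol with the acidic 7-hydroxyl of umbelliferone; the tertiary C7 hydroxyl and the hindered, axial, neopentyl-type C10 hydroxyl should not form oxyphosphonium ions at a useful rate, so only C1 is arylated.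

Step 14
Reactants: 22 7-({(3R)-5-[(1R,3S,6S)-3,6-dihydroxy-2,2,6-trimethylcyclohexyl]-3-methyl-3-[(triethylsilyl)oxy]pentyl}oxy)-2H-chromen-2-one
Product: 23 7-({(3R)-5-[(1R,3S,6S)-3,6-dihydroxy-2,2,6-trimethylcyclohexyl]-3-hydroxy-3-methylpentyl}oxy)-2H-chromen-2-one (CNP0210598.2)
Conditions: HF·pyridine, pyridine, THF, 0 °C → rt
Reagents that add atoms: none
Why: Fluoride-induced cleavage of the tertiary triethylsilyl ether with pyridine-buffered HF, conditions under which neither the coumarin lactone nor the tertiary alcohols should suffer.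

**Compound list**

1 | (R)-linalool, (3R)-3,7-dimethylocta-1,6-dien-3-ol | C=C[C@](C)(O)CCC=C(C)C | starting material
2 | triethyl{[(3R)-3,7-dimethylocta-1,6-dien-3-yl]oxy}silane | C=C[C@](C)(O[Si](CC)(CC)CC)CCC=C(C)C | intermediate
3 | secondary ozonide, 3,3-dimethyl-5-{(3R)-3-methyl-3-[(triethylsilyl)oxy]pent-4-en-1-yl}-1,2,4-trioxolane (not isolated) | CC1(C)OOC(CC[C@@](C)(O[Si](CC)(CC)CC)C=C)O1 | intermediate
4 | (4R)-4-methyl-4-[(triethylsilyl)oxy]hex-5-enal | O=CCC[C@@](C)(O[Si](CC)(CC)CC)C=C | intermediate
5 | nitromethane | C[N+](=O)[O-] | starting material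
6 | (5R)-5-methyl-1-nitro-5-[(triethylsilyl)oxy]hept-6-en-2-ol (both C2 epimers) | O=[N+]([O-])CC(O)CC[C@@](C)(O[Si](CC)(CC)CC)C=C | intermediate
7 | nitro mesylate, (5R)-5-methyl-1-nitro-5-[(triethylsilyl)oxy]hept-6-en-2-yl methanesulfonate (not isolated) | O=[N+]([O-])CC(OS(C)(=O)=O)CC[C@@](C)(O[Si](CC)(CC)CC)C=C | intermediate
8 | (1E,5R)-5-methyl-1-nitro-5-[(triethylsilyl)oxy]hepta-1,6-diene | O=[N+]([O-])/C=C/CC[C@@](C)(O[Si](CC)(CC)CC)C=C | intermediate
9 | isobutyraldehyde | CC(C)C=O | starting material
10 | (3R,6R)-2,2,6-trimethyl-3-(nitromethyl)-6-[(triethylsilyl)oxy]oct-7-enal | O=CC(C)(C)[C@H](C[N+](=O)[O-])CC[C@@](C)(O[Si](CC)(CC)CC)C=C | intermediate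
11 | bromomagnesium nitronate of 10 (not isolated) | O=CC(C)(C)[C@H](C=[N+]([O-])O[Mg]Br)CC[C@@](C)(O[Si](CC)(CC)CC)C=C | intermediate
12 | (5R,8R)-4,4,8-trimethyl-5-(nitromethyl)-8-[(triethylsilyl)oxy]deca-1,9-dien-3-ol (both C3 epimers) | C=CC(O)C(C)(C)[C@H](C[N+](=O)[O-])CC[C@@](C)(O[Si](CC)(CC)CC)C=C | intermediate
13 | (5R,8R)-4,4,8-trimethyl-5-(nitromethyl)-8-[(triethylsilyl)oxy]deca-1,9-dien-3-one | C=CC(=O)C(C)(C)[C@H](C[N+](=O)[O-])CC[C@@](C)(O[Si](CC)(CC)CC)C=C | intermediate
14 | (3R,4R)-2,2-dimethyl-3-{(3R)-3-methyl-3-[(triethylsilyl)oxy]pent-4-en-1-yl}-4-nitrocyclohexan-1-one (side chain and nitro group trans) | CC1(C)[C@@H](CC[C@@](C)(O[Si](CC)(CC)CC)C=C)[C@H]([N+](=O)[O-])CCC1=O | intermediate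
15 | (1S,3R,4R)-2,2-dimethyl-3-{(3R)-3-methyl-3-[(triethylsilyl)oxy]pent-4-en-1-yl}-4-nitrocyclohexan-1-ol (hydroxyl trans to the side chain) | CC1(C)[C@@H](CC[C@@](C)(O[Si](CC)(CC)CC)C=C)[C@H]([N+](=O)[O-])CC[C@@H]1O | intermediate
16 | sodium nitronate of 15 (not isolated) | CC1(C)[C@@H](CC[C@@](C)(O[Si](CC)(CC)CC)C=C)C(=[N+]([O-])[O-])CC[C@@H]1O.[Na+] | intermediate
17 | (2R,4S)-4-hydroxy-3,3-dimethyl-2-{(3R)-3-methyl-3-[(triethylsilyl)oxy]pent-4-en-1-yl}cyclohexan-1-one | CC1(C)[C@@H](CC[C@@](C)(O[Si](CC)(CC)CC)C=C)C(=O)CC[C@@H]1O | intermediate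
18 | (1S,2R,4S)-1,3,3-trimethyl-2-{(3R)-3-methyl-3-[(triethylsilyl)oxy]pent-4-en-1-yl}cyclohexane-1,4-diol | CC1(C)[C@@H](CC[C@@](C)(O[Si](CC)(CC)CC)C=C)[C@@](C)(O)CC[C@@H]1O | intermediate
19 | trialkylborane, the B-alkyl-9-borabicyclo[3.3.1]nonane from 18 with boron on C1 (not isolated) | CC1(C)[C@@H](CC[C@@](C)(O[Si](CC)(CC)CC)CCB2C3CCCC2CCC3)[C@@](C)(O)CC[C@@H]1O | intermediate
20 | (1S,2R,4S)-2-{(3R)-5-hydroxy-3-methyl-3-[(triethylsilyl)oxy]pentyl}-1,3,3-trimethylcyclohexane-1,4-diol | CC1(C)[C@@H](CC[C@@](C)(O[Si](CC)(CC)CC)CCO)[C@@](C)(O)CC[C@@H]1O | intermediate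
21 | umbelliferone, 7-hydroxy-2H-chromen-2-one | O=c1ccc2ccc(O)cc2o1 | starting material
22 | 7-({(3R)-5-[(1R,3S,6S)-3,6-dihydroxy-2,2,6-trimethylcyclohexyl]-3-methyl-3-[(triethylsilyl)oxy]pentyl}oxy)-2H-chromen-2-one | CC1(C)[C@@H](CC[C@@](C)(O[Si](CC)(CC)CC)CCOc2ccc3ccc(=O)oc3c2)[C@@](C)(O)CC[C@@H]1O | intermediate
23 | 7-({(3R)-5-[(1R,3S,6S)-3,6-dihydroxy-2,2,6-trimethylcyclohexyl]-3-hydroxy-3-methylpentyl}oxy)-2H-chromen-2-one | CC1(C)[C@@H](CC[C@@](C)(O)CCOc2ccc3ccc(=O)oc3c2)[C@@](C)(O)CC[C@@H]1O | target

**Step count**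

Total: 14 steps. Longest linear sequence: 14 steps, from (R)-linalool.

**Steps most likely to fail**

Step 6. The vinyl Grignard reagent may attack the nitronate, or the nitronate may undergo Henry-type oligomerisation with unreacted aldehyde, instead of clean addition to the aldehyde. The fallback sets out from 10 and avoids any basic organometallic. Chlorite oxidation (NaClO2, NaH2PO4, 2-methylbut-2-ene, t-BuOH/H2O) should give (3R,6R)-2,2,6-trimethyl-3-(nitromethyl)-6-[(triethylsilyl)oxy]oct-7-enoic acid F1. Neutral activation with 1-chloro-N,N,2-trimethylprop-1-en-1-amine in CH2Cl2 should convert it into (3R,6R)-2,2,6-trimethyl-3-(nitromethyl)-6-[(triethylsilyl)oxy]oct-7-enoyl chloride F2, which cannot form a ketene because C11 is quaternary. Acylative Stille coupling with tributyl(vinyl)stannane and Pd(PPh3)4 (zerovalent palladium) in THF at 50 °C should then give the vinyl ketone. The fallback comes back to the route at 13 and replaces steps 6 and 7.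

Step 11. The methyl group may be delivered to the face syn to the C6 side chain, through the chair with that chain axial, or the ketone may enolise with epimerisation at C6. The fallback sets out from 17 and delivers oxygen instead of carbon from the open face. Non-basic methylenation with Zn/CH2Br2/TiCl4 in THF should give (1S,3S)-2,2-dimethyl-4-methylidene-3-{(3R)-3-methyl-3-[(triethylsilyl)oxy]pent-4-en-1-yl}cyclohexan-1-ol F3. One equivalent of m-CPBA (NaHCO3, CH2Cl2, 0 °C) should epoxidise the 1,1-disubstituted exocyclic alkene in preference to the monosubstituted vinyl group and give (3S,4R,6S)-5,5-dimethyl-4-{(3R)-3-methyl-3-[(triethylsilyl)oxy]pent-4-en-1-yl}-1-oxaspiro[2.5]octan-6-ol F4. LiBHEt3 should open the epoxide at the CH2 carbon and turn it into the C7 methyl group. This gives the right carbinol precisely in the case that reagents prefer the face from which the organocerium reagent added wrongly. The fallback comes back to the route at 18.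

Step 9. Hydride may be delivered along the axial path, giving the equatorial C10 alcohol, or the borohydride may be consumed by deprotonation next to the nitro group. The fallback sets out from 14 and replaces substrate control by reagent control. A Corey–Bakshi–Shibata reduction with (R)-1-methyl-3,3-diphenyltetrahydro-1H,3H-pyrrolo[1,2-c][1,3,2]oxazaborole (20 mol %) and catecholborane in toluene at −78 °C distinguishes the quaternary C11 from the C9 methylene and should give the (10S) alcohol. The neutral borane neither deprotonates the nitroalkane nor hydroborates the vinyl group at this temperature. The fallback comes back to the route at 15 and makes no compound outside the list (entry F0).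

**Further compounds**

F1 | step 6 | (3R,6R)-2,2,6-trimethyl-3-(nitromethyl)-6-[(triethylsilyl)oxy]oct-7-enoic acid | OC(=O)C(C)(C)[C@H](C[N+](=O)[O-])CC[C@@](C)(O[Si](CC)(CC)CC)C=C
F2 | step 6 | (3R,6R)-2,2,6-trimethyl-3-(nitromethyl)-6-[(triethylsilyl)oxy]oct-7-enoyl chloride | ClC(=O)C(C)(C)[C@H](C[N+](=O)[O-])CC[C@@](C)(O[Si](CC)(CC)CC)C=C
F3 | step 11 | (1S,3S)-2,2-dimethyl-4-methylidene-3-{(3R)-3-methyl-3-[(triethylsilyl)oxy]pent-4-en-1-yl}cyclohexan-1-ol | CC1(C)[C@@H](CC[C@@](C)(O[Si](CC)(CC)CC)C=C)C(=C)CC[C@@H]1O
F4 | step 11 | (3S,4R,6S)-5,5-dimethyl-4-{(3R)-3-methyl-3-[(triethylsilyl)oxy]pent-4-en-1-yl}-1-oxaspiro[2.5]octan-6-ol | CC1(C)[C@@H](CC[C@@](C)(O[Si](CC)(CC)CC)C=C)[C@@]2(OC2)CC[C@@H]1O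
F0 | step 9 | none | none
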